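**Leftover earns.** The Ja left standing in a vessel is what earns Jb, and Jb stands on the left of no step, so each vessel's yield is the rate constant 0.056 s⁻¹ times its Ja-seconds.

common to all: Ja 17 mM

| run | remark | time |
|---|---|---|
| violet | one stirred flow tank at steady state, fed with the mixture as stated, mean residence time 15 s |  |
| amber | everything together in a closed stirred flask, run for 15 s | 15 s |
| green | a tube with plug flow, the mixed feed as stated, residence time 15 s | 15 s |

- the set-up with the highest amount of Jb at the outlet or at the end, in percent of the Ja put in ("none" if the first two lie within 2 percentage points) (violet / amber / green / none)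
- amount of Jb at the outlet or at the end, in percent of the Ja put in, violet
- amount of Jb at the outlet or at the end, in percent of the Ja put in, amber
- amount of Jb at the outlet or at the end, in percent of the Ja put in, green

- percentages count the Ja that a species holds: one Jg counts as two
- two of one species on the left: rate k times its square, two consumed each time
- the stated concentrations are those of everything mixed, before any reaction; amounts are the same in each set-up
- run time (amber): 15 s

    Jc → Je (k1 = 0.059 s⁻¹)
    Ja → Jc (k2 = 0.052 s⁻¹)
    2 Ja → Jg (k3 = 4.1 M⁻¹ s⁻¹)
    Ja → Jb (k4 = 0.056 s⁻¹)
    Ja ⇌ Jf (K5 = 1.7, k5 = 0.069 s⁻¹)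
    Jc ⇌ Jd (K6 = 6.8, k6 = 0.035 s⁻¹)

**Two extremes.** Amber and green share one history of 15 s, so one integral serves both. First, suppose Jf is a one-way drain. Ja then falls at first order k = 0.177 s⁻¹, plus a second-order loss to Jg that starts at g = 0.139 s⁻¹. Integrating gives the logarithm of 1 + (g/k)(1 − e^(−kt)), divided by g, which is 3.94 s. Second, suppose Jf takes nothing. Then k = 0.108 s⁻¹, and the same formula gives 5.10 s.

**Between them.** Jf returns to Ja with a lifetime of 24.6 s, longer than the run, so the real flask lies nearer the first extreme. For the return I take a plain guess: I let it act for 7.50 s, which gives 26.2%, and I place the flask that far along the gap. That gives 4.24 s of Ja-seconds, the time integral of Ja divided by its charge, and so Jb of 23.7%.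

**Stirred tank.** Violet is algebra. The Jf balance cuts the net drain, making the first-order rate 0.151 s⁻¹, and the quadratic leaves Ja at 26.2% of the feed. That is 3.94 s of Ja-seconds and Jb of 22.1%. Violet trails amber and green by 1.7 percentage points, and those two share one history, so the first two are level and I say none.

**The check.** The forecast says none, with 22%, 24.3% and 24.3% for violet, amber and green, since “The closed flask and the plug-flow tube have the same 15 s history”.

The flask gives none, with 22.0%, 23.7% and 23.7%.

Amber ends with 19.3% as Jf. Its Jb reads back as 4.23 s of Ja-seconds, against my guessed placing of 4.24 s.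

**Thinner charge.** With 4.2 mM of Ja, g shrinks to 0.0344 s⁻¹. The extremes become 4.83 s and 6.61 s, and the same placing gives 5.30 s of Ja-seconds, so Jb of 29.7%. That flask gives 29.2%.

Its constants were set for the occasion; the rest is arithmetic.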